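**Retrosynthetic overview**

1. Endgame: acylate the C8 alcohol with (R)-2-methylbutanoic acid, oxidise the C14 methyl to CO2Me (SeO2 ene/[2,3] oxidation, which also gives the cis ring alkene), and methylenate the lactone.
2. trans-γ-Lactone ⇐ C6 ketone carrying a C7 acetic ester, by chelation-controlled reduction and lactonization with inversion at C6.
3. Ten-membered ring (key step) ⇐ anionic oxy-Cope [3,3] rearrangement of a trans-1,2-dialkenylcyclohexanol: forms C8–C9, cleaves C1–C6, sets C8; the enolate is alkylated in the same flask (C7–C11).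
4. Dialkenylcyclohexanol ⇐ (Z)-2-(PMB-oxy)vinyllithium + trans-2-isopropenyl-5-(silyloxymethyl)cyclohexanone ⇐ (R)-cyclohex-3-ene-1-carboxylic acid (iodolactonization, iron-catalysed alkenylation).
5. Ring order: six-membered ring bought → ten-membered ring by ring expansion → five-membered lactone last.

Assumption: (R)-cyclohex-3-ene-1-carboxylic acid and (R)-2-methylbutanoic acid are bought as single enantiomers (the target SMILES encodes the 2R acyl group); labels C1–C15 follow germacrane numbering of the target (C6 lactone O–CH, C7, C8 acyloxy CH, C9, C10 ester-bearing alkene carbon, C1 alkene CH, C4 the CH carrying C15H2OH, C11–C13 the methylene-lactone carbons, C14 the ester carbon).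

**Route**

Step 1
Reactants: 1 (R)-cyclohex-3-ene-1-carboxylic acid
Product: 2 (1R,4R,5R)-4-iodo-6-oxabicyclo[3.2.1]octan-7-one
Conditions: I2, KI, NaHCO3, H2O, rt, dark
Reagents that add atoms: iodine, II
Why: Iodolactonization: the carboxylate opens the iodonium ion from its own face, so the lactone C–O bond forms cis to the bought stereocentre and the C–I bond trans-diaxial to it, which marks the carbon of the later ketone and the carbon of the later alkenyl group.

Step 2
Reactants: 2 (1R,4R,5R)-4-iodo-6-oxabicyclo[3.2.1]octan-7-one; 3 isopropenylmagnesium bromide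
Product: 4 (1R,4S,5R)-4-(prop-1-en-2-yl)-6-oxabicyclo[3.2.1]octan-7-one
Conditions: 3 (slow addition), FeCl3 (5 mol %), TMEDA, THF, 0 °C
Reagents that add atoms: none
Why: Iron-catalysed Kumada-type cross-coupling of a secondary alkyl iodide with an alkenyl Grignard reagent runs through a carbon radical that is captured on the face away from the lactone bridge (alkenyl trans to the C–O bond) and is much faster than Grignard addition to the lactone when the reagent is added slowly at 0 °C; the new centre also lies alpha to the later ketone and can be corrected there.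

Step 3
Reactants: 4 (1R,4S,5R)-4-(prop-1-en-2-yl)-6-oxabicyclo[3.2.1]octan-7-one
Product: 5 (1R,2S,5R)-5-(hydroxymethyl)-2-(prop-1-en-2-yl)cyclohexan-1-ol
Conditions: LiAlH4, THF, 0 °C → rt
Reagents that add atoms: none
Why: Hydride reduction of the lactone to the diol creates no stereocentre and leaves the isolated alkene untouched.

Step 4
Reactants: 5 (1R,2S,5R)-5-(hydroxymethyl)-2-(prop-1-en-2-yl)cyclohexan-1-ol
Product: 6 (1R,2S,5R)-5-{[(tert-butyldimethylsilyl)oxy]methyl}-2-(prop-1-en-2-yl)cyclohexan-1-ol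
Conditions: TBSCl, imidazole, CH2Cl2, 0 °C
Reagents that add atoms: tert-butyldimethylsilyl chloride, CC(C)(C)[Si](C)(C)Cl
Why: Chemoselective silylation of the primary alcohol, the equatorial secondary alcohol next to the isopropenyl group being far more hindered.

Step 5
Reactants: 6 (1R,2S,5R)-5-{[(tert-butyldimethylsilyl)oxy]methyl}-2-(prop-1-en-2-yl)cyclohexan-1-ol
Product: 7 (2S,5R)-5-{[(tert-butyldimethylsilyl)oxy]methyl}-2-(prop-1-en-2-yl)cyclohexan-1-one
Conditions: Dess–Martin periodinane, CH2Cl2, rt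
Reagents that add atoms: none
Why: Dess–Martin oxidation of the secondary alcohol under mild non-basic conditions gives the ketone with its 2- and 5-substituents already trans-diequatorial, the thermodynamically favoured arrangement, so the enolisable alpha centre is not at risk.

Step 6
Reactants: 8 4-methoxybenzyl alcohol; 9 ethyl vinyl ether
Product: 10 4-methoxybenzyl vinyl ether
Conditions: Pd(OAc)2 (2 mol %), 1,10-phenanthroline, 9 (excess, as solvent), rt
Reagents that add atoms: none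
Why: Palladium-catalysed transfer vinylation (transetherification) moves the vinyl group of excess ethyl vinyl ether onto the benzylic alcohol.

Step 7
Reactants: 10 4-methoxybenzyl vinyl ether
Product: 12 (Z)-1-bromo-2-[(4-methoxybenzyl)oxy]ethene, via dibromo ether 11 (not isolated)
Conditions: Br2, CH2Cl2, −78 °C; then DBU, −78 °C → rt
Reagents that add atoms: bromine, BrBr
Why: Electrophilic addition of bromine to the enol ether and base-induced dehydrobromination of the resulting 1,2-dibromo ether (loss of the alpha bromide through an oxocarbenium-like transition state) give the beta-bromo enol ether mainly as the Z isomer, as for the ethyl analogue, and the minor E isomer is removed by chromatography.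

Step 8
Reactants: 7 (2S,5R)-5-{[(tert-butyldimethylsilyl)oxy]methyl}-2-(prop-1-en-2-yl)cyclohexan-1-one; 12 (Z)-1-bromo-2-[(4-methoxybenzyl)oxy]ethene
Product: 14 (1S,2S,5R)-5-{[(tert-butyldimethylsilyl)oxy]methyl}-1-{(Z)-2-[(4-methoxybenzyl)oxy]ethenyl}-2-(prop-1-en-2-yl)cyclohexan-1-ol, via vinyllithium 13 (not isolated)
Conditions: 12, t-BuLi (2 equiv), Et2O, −78 °C; then 7, −78 °C; H2O
Reagents that add atoms: none
Why: Lithium–bromine exchange gives the oxygen-chelated and configurationally stable Z-vinyllithium, which adds to the ketone (1,2-addition) from the equatorial side as vinyl and alkyl lithium reagents do with menthone-type ketones, setting the carbinol centre with axial OH and the two alkenyl groups trans-diequatorial.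

Step 9
Reactants: 14 (1S,2S,5R)-5-{[(tert-butyldimethylsilyl)oxy]methyl}-1-{(Z)-2-[(4-methoxybenzyl)oxy]ethenyl}-2-(prop-1-en-2-yl)cyclohexan-1-ol; 15 methyl bromoacetate
Product: 17 methyl 2-[(1R,2R,4E,8R)-8-{[(tert-butyldimethylsilyl)oxy]methyl}-2-[(4-methoxybenzyl)oxy]-4-methyl-10-oxocyclodec-4-en-1-yl]acetate, via potassium enolate 16 (not isolated)
Conditions: KN(SiMe3)2, THF, 0 → 40 °C; then −78 °C, BrCH2CO2Me
Reagents that add atoms: none
Why: Anionic oxy-Cope rearrangement, a [3,3]-sigmatropic shift through the chair transition state of the trans-diequatorial dialkenyl alkoxide, breaks C1–C6 and forms C8–C9 with the E ring alkene and with chirality transfer to C8 (the Z enol ether oxygen sits pseudo-axial, bridged to the alkoxide by K+, which gives 8R), and the regiodefined enolate, kept chelated to the C8 ether oxygen, is C-alkylated on its open face anti to C9 (Fráter–Seebach sense), placing C11 cis to the C8 oxygen.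

Step 10
Reactants: 17 methyl 2-[(1R,2R,4E,8R)-8-{[(tert-butyldimethylsilyl)oxy]methyl}-2-[(4-methoxybenzyl)oxy]-4-methyl-10-oxocyclodec-4-en-1-yl]acetate
Product: 19 2-[(1S,2R,4E,8R,10S)-8-{[(tert-butyldimethylsilyl)oxy]methyl}-10-hydroxy-2-[(4-methoxybenzyl)oxy]-4-methylcyclodec-4-en-1-yl]acetic acid, via hydroxy ester 18 (not isolated)
Conditions: Zn(BH4)2, Et2O, −20 °C; then LiOH, THF/H2O, rt; 1 M HCl to pH 4
Reagents that add atoms: lithium hydroxide, [Li+].[OH-]
Why: Chelation-controlled hydride reduction (zinc bridges the ketone and the beta-PMB ether oxygen and hydride enters from the exposed face of the chelate) gives the 1,3-syn 6S alcohol, and saponification in the same flask delivers the open hydroxy acid even if some cis-lactone had formed.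

Step 11
Reactants: 19 2-[(1S,2R,4E,8R,10S)-8-{[(tert-butyldimethylsilyl)oxy]methyl}-10-hydroxy-2-[(4-methoxybenzyl)oxy]-4-methylcyclodec-4-en-1-yl]acetic acid
Product: 20 (3aR,4R,6E,10R,11aR)-10-{[(tert-butyldimethylsilyl)oxy]methyl}-4-[(4-methoxybenzyl)oxy]-6-methyl-3a,4,5,8,9,10,11,11a-octahydrocyclodeca[b]furan-2(3H)-one
Conditions: PPh3, DIAD, THF, 0 °C
Reagents that add atoms: none
Why: Mitsunobu lactonization: the C6 hydroxyl is turned into an oxyphosphonium leaving group and displaced intramolecularly by the carboxylate in a 5-exo SN2 reaction with inversion (6S to 6R), which gives the trans-fused gamma-lactone.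

Step 12
Reactants: 20 (3aR,4R,6E,10R,11aR)-10-{[(tert-butyldimethylsilyl)oxy]methyl}-4-[(4-methoxybenzyl)oxy]-6-methyl-3a,4,5,8,9,10,11,11a-octahydrocyclodeca[b]furan-2(3H)-one
Product: 23 (3aR,4R,6E,10R,11aR)-10-{[(tert-butyldimethylsilyl)oxy]methyl}-4-[(4-methoxybenzyl)oxy]-6-methyl-3-methylidene-3a,4,5,8,9,10,11,11a-octahydrocyclodeca[b]furan-2(3H)-one, via Mannich base 21 (not isolated), via ammonium iodide 22 (not isolated)
Conditions: LiN(SiMe3)2, THF, −78 °C; Me2N=CH2 I (Eschenmoser's salt), −78 → 0 °C; then MeI, rt; then DBU, rt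
Reagents that add atoms: Eschenmoser's salt (N,N-dimethylmethyleneiminium iodide), C=[N+](C)C.[I-]
Why: Alpha-methylenation of the lactone by Mannich reaction of its lithium enolate with Eschenmoser's salt, N-methylation and base-induced elimination of trimethylamine; the transient C11 centre disappears and no other stereocentre is acidic.

Step 13
Reactants: 23 (3aR,4R,6E,10R,11aR)-10-{[(tert-butyldimethylsilyl)oxy]methyl}-4-[(4-methoxybenzyl)oxy]-6-methyl-3-methylidene-3a,4,5,8,9,10,11,11a-octahydrocyclodeca[b]furan-2(3H)-one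
Product: 24 (3aR,4R,6E,10R,11aR)-10-{[(tert-butyldimethylsilyl)oxy]methyl}-6-(hydroxymethyl)-4-[(4-methoxybenzyl)oxy]-3-methylidene-3a,4,5,8,9,10,11,11a-octahydrocyclodeca[b]furan-2(3H)-one (C2 and C9 now cis across C1=C10)
Conditions: SeO2 (0.5 equiv), t-BuOOH, CH2Cl2, rt
Reagents that add atoms: selenium dioxide, O=[Se]=O; tert-butyl hydroperoxide, CC(C)(C)OO
Why: Riley oxidation: an ene reaction of SeO2 at C1 with a C14 hydrogen and a [2,3]-sigmatropic shift of the allylseleninic acid put oxygen on C14 and re-form C1=C10 with the new C–O carbon trans to C2, so the methyl group is oxidised and the strained trans ring alkene becomes the more stable cis ring alkene of the target in one step, as is known for germacranolides carrying the same alpha-methylene lactone.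

Step 14
Reactants: 24 (3aR,4R,6E,10R,11aR)-10-{[(tert-butyldimethylsilyl)oxy]methyl}-6-(hydroxymethyl)-4-[(4-methoxybenzyl)oxy]-3-methylidene-3a,4,5,8,9,10,11,11a-octahydrocyclodeca[b]furan-2(3H)-one
Product: 26 (3aR,4R,6E,10R,11aR)-10-{[(tert-butyldimethylsilyl)oxy]methyl}-4-[(4-methoxybenzyl)oxy]-3-methylidene-2-oxo-2,3,3a,4,5,8,9,10,11,11a-decahydrocyclodeca[b]furan-6-carboxylic acid, via enal 25 (not isolated)
Conditions: TEMPO (cat.), PhI(OAc)2, CH2Cl2, rt; then NaClO2, NaH2PO4, 2-methyl-2-butene, t-BuOH/H2O, 0 °C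
Reagents that add atoms: sodium chlorite, [Na+].[O-]Cl=O
Why: Oxoammonium (TEMPO) oxidation of the primary allylic alcohol to the enal followed by Pinnick oxidation in the same flask gives the conjugated acid without touching the alkene geometry, the PMB ether or the alpha-methylene lactone.

Step 15
Reactants: 26 (3aR,4R,6E,10R,11aR)-10-{[(tert-butyldimethylsilyl)oxy]methyl}-4-[(4-methoxybenzyl)oxy]-3-methylidene-2-oxo-2,3,3a,4,5,8,9,10,11,11a-decahydrocyclodeca[b]furan-6-carboxylic acid
Product: 27 methyl (3aR,4R,6E,10R,11aR)-10-{[(tert-butyldimethylsilyl)oxy]methyl}-4-[(4-methoxybenzyl)oxy]-3-methylidene-2-oxo-2,3,3a,4,5,8,9,10,11,11a-decahydrocyclodeca[b]furan-6-carboxylate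
Conditions: MeI, KHCO3, DMF, rt
Reagents that add atoms: iodomethane, CI
Why: SN2 O-methylation of the carboxylate under weakly basic conditions that do not add nucleophiles to the alpha-methylene lactone.

Step 16
Reactants: 27 methyl (3aR,4R,6E,10R,11aR)-10-{[(tert-butyldimethylsilyl)oxy]methyl}-4-[(4-methoxybenzyl)oxy]-3-methylidene-2-oxo-2,3,3a,4,5,8,9,10,11,11a-decahydrocyclodeca[b]furan-6-carboxylate
Product: 28 methyl (3aR,4R,6E,10R,11aR)-10-{[(tert-butyldimethylsilyl)oxy]methyl}-4-hydroxy-3-methylidene-2-oxo-2,3,3a,4,5,8,9,10,11,11a-decahydrocyclodeca[b]furan-6-carboxylate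
Conditions: DDQ, CH2Cl2/pH 7 buffer, 0 °C
Reagents that add atoms: none
Why: Oxidative PMB ether cleavage (hydride abstraction by DDQ and hydrolysis of the oxocarbenium ion) frees only the C8 hydroxyl and leaves the silyl ether and the electron-poor alkenes alone.

Step 17
Reactants: 28 methyl (3aR,4R,6E,10R,11aR)-10-{[(tert-butyldimethylsilyl)oxy]methyl}-4-hydroxy-3-methylidene-2-oxo-2,3,3a,4,5,8,9,10,11,11a-decahydrocyclodeca[b]furan-6-carboxylate; 29 (R)-2-methylbutanoic acid
Product: 30 methyl (3aS,4R,6E,10R,11aR)-10-{[(tert-butyldimethylsilyl)oxy]methyl}-3-methylidene-4-{[(2R)-2-methylbutanoyl]oxy}-2-oxo-2,3,3a,4,5,8,9,10,11,11a-decahydrocyclodeca[b]furan-6-carboxylate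
Conditions: DCC, DMAP (cat.), CH2Cl2, 0 °C → rt
Reagents that add atoms: none
Why: Steglich esterification acylates the C8 alcohol with retention at C8 and, at low temperature with catalytic DMAP, without epimerising the alpha stereocentre of the bought acid.

Step 18
Reactants: 30 methyl (3aS,4R,6E,10R,11aR)-10-{[(tert-butyldimethylsilyl)oxy]methyl}-3-methylidene-4-{[(2R)-2-methylbutanoyl]oxy}-2-oxo-2,3,3a,4,5,8,9,10,11,11a-decahydrocyclodeca[b]furan-6-carboxylate
Product: 31 methyl (3aS,4R,6E,10R,11aR)-10-(hydroxymethyl)-3-methylidene-4-{[(2R)-2-methylbutanoyl]oxy}-2-oxo-2,3,3a,4,5,8,9,10,11,11a-decahydrocyclodeca[b]furan-6-carboxylate (CNP0141952.3)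
Conditions: HF·pyridine, THF/pyridine, 0 °C → rt
Reagents that add atoms: none
Why: Desilylation of the primary TBS ether with buffered HF·pyridine, conditions under which the lactone, both esters and the stereocentres are stable, completes the target.

**Compound list**

1 | (R)-cyclohex-3-ene-1-carboxylic acid | C1[C@H](C(=O)O)CCC=C1 | starting material
2 | (1R,4R,5R)-4-iodo-6-oxabicyclo[3.2.1]octan-7-one | O=C1O[C@@H]2C[C@H]1CC[C@H]2I | intermediate
3 | isopropenylmagnesium bromide | CC(=C)[Mg]Br | starting material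
4 | (1R,4S,5R)-4-(prop-1-en-2-yl)-6-oxabicyclo[3.2.1]octan-7-one | O=C1O[C@@H]2C[C@H]1CC[C@H]2C(C)=C | intermediate
5 | (1R,2S,5R)-5-(hydroxymethyl)-2-(prop-1-en-2-yl)cyclohexan-1-ol (all substituents equatorial) | O[C@@H]1C[C@H](CO)CC[C@H]1C(C)=C | intermediate
6 | (1R,2S,5R)-5-{[(tert-butyldimethylsilyl)oxy]methyl}-2-(prop-1-en-2-yl)cyclohexan-1-ol | O[C@@H]1C[C@H](CO[Si](C)(C)C(C)(C)C)CC[C@H]1C(C)=C | intermediate
7 | (2S,5R)-5-{[(tert-butyldimethylsilyl)oxy]methyl}-2-(prop-1-en-2-yl)cyclohexan-1-one (trans) | O=C1C[C@H](CO[Si](C)(C)C(C)(C)C)CC[C@H]1C(C)=C | intermediate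
8 | 4-methoxybenzyl alcohol | COc1ccc(CO)cc1 | starting material
9 | ethyl vinyl ether | CCOC=C | starting material
10 | 4-methoxybenzyl vinyl ether | COc1ccc(COC=C)cc1 | intermediate
11 | 1-[(1,2-dibromoethoxy)methyl]-4-methoxybenzene (racemic, not isolated) | COc1ccc(COC(Br)CBr)cc1 | intermediate
12 | (Z)-1-bromo-2-[(4-methoxybenzyl)oxy]ethene | COc1ccc(CO/C=C\Br)cc1 | intermediate
13 | (Z)-2-[(4-methoxybenzyl)oxy]ethenyllithium (not isolated) | COc1ccc(CO/C=C\[Li])cc1 | intermediate
14 | (1S,2S,5R)-5-{[(tert-butyldimethylsilyl)oxy]methyl}-1-{(Z)-2-[(4-methoxybenzyl)oxy]ethenyl}-2-(prop-1-en-2-yl)cyclohexan-1-ol (OH axial, three carbon substituents equatorial) | O[C@@]1(/C=C\OCc2ccc(OC)cc2)C[C@H](CO[Si](C)(C)C(C)(C)C)CC[C@H]1C(C)=C | intermediate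
15 | methyl bromoacetate | COC(=O)CBr | starting material
16 | potassium (1Z,3R,5E,9R)-9-{[(tert-butyldimethylsilyl)oxy]methyl}-3-[(4-methoxybenzyl)oxy]-5-methylcyclodeca-1,5-dien-1-olate (not isolated) | [K+].[O-]/C1=C\[C@H](OCc2ccc(OC)cc2)C/C(C)=C/CC[C@@H](CO[Si](C)(C)C(C)(C)C)C1 | intermediate
17 | methyl 2-[(1R,2R,4E,8R)-8-{[(tert-butyldimethylsilyl)oxy]methyl}-2-[(4-methoxybenzyl)oxy]-4-methyl-10-oxocyclodec-4-en-1-yl]acetate | COC(=O)C[C@H]1C(=O)C[C@H](CO[Si](C)(C)C(C)(C)C)CC/C=C(\C)C[C@H]1OCc2ccc(OC)cc2 | intermediate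
18 | methyl 2-[(1S,2R,4E,8R,10S)-8-{[(tert-butyldimethylsilyl)oxy]methyl}-10-hydroxy-2-[(4-methoxybenzyl)oxy]-4-methylcyclodec-4-en-1-yl]acetate (not isolated) | COC(=O)C[C@H]1[C@@H](O)C[C@H](CO[Si](C)(C)C(C)(C)C)CC/C=C(\C)C[C@H]1OCc2ccc(OC)cc2 | intermediate
19 | 2-[(1S,2R,4E,8R,10S)-8-{[(tert-butyldimethylsilyl)oxy]methyl}-10-hydroxy-2-[(4-methoxybenzyl)oxy]-4-methylcyclodec-4-en-1-yl]acetic acid | OC(=O)C[C@H]1[C@@H](O)C[C@H](CO[Si](C)(C)C(C)(C)C)CC/C=C(\C)C[C@H]1OCc2ccc(OC)cc2 | intermediate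
20 | (3aR,4R,6E,10R,11aR)-10-{[(tert-butyldimethylsilyl)oxy]methyl}-4-[(4-methoxybenzyl)oxy]-6-methyl-3a,4,5,8,9,10,11,11a-octahydrocyclodeca[b]furan-2(3H)-one (trans-fused lactone) | C1C(=O)O[C@@H]2C[C@H](CO[Si](C)(C)C(C)(C)C)CC/C=C(\C)C[C@@H](OCc3ccc(OC)cc3)[C@@H]12 | intermediate
21 | 3-[(dimethylamino)methyl] derivative of 20 (C11 epimers, not isolated) | CN(C)CC1C(=O)O[C@@H]2C[C@H](CO[Si](C)(C)C(C)(C)C)CC/C=C(\C)C[C@@H](OCc3ccc(OC)cc3)[C@@H]12 | intermediate
22 | 3-[(trimethylammonio)methyl] derivative of 20, iodide (C11 epimers, not isolated) | [I-].C[N+](C)(C)CC1C(=O)O[C@@H]2C[C@H](CO[Si](C)(C)C(C)(C)C)CC/C=C(\C)C[C@@H](OCc3ccc(OC)cc3)[C@@H]12 | intermediate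
23 | (3aR,4R,6E,10R,11aR)-10-{[(tert-butyldimethylsilyl)oxy]methyl}-4-[(4-methoxybenzyl)oxy]-6-methyl-3-methylidene-3a,4,5,8,9,10,11,11a-octahydrocyclodeca[b]furan-2(3H)-one (C2 and C9 trans across C1=C10) | C=C1C(=O)O[C@@H]2C[C@H](CO[Si](C)(C)C(C)(C)C)CC/C=C(\C)C[C@@H](OCc3ccc(OC)cc3)[C@@H]12 | intermediate
24 | (3aR,4R,6E,10R,11aR)-10-{[(tert-butyldimethylsilyl)oxy]methyl}-6-(hydroxymethyl)-4-[(4-methoxybenzyl)oxy]-3-methylidene-3a,4,5,8,9,10,11,11a-octahydrocyclodeca[b]furan-2(3H)-one (C2 and C9 cis across C1=C10) | C=C1C(=O)O[C@@H]2C[C@H](CO[Si](C)(C)C(C)(C)C)CC/C=C(/CO)C[C@@H](OCc3ccc(OC)cc3)[C@@H]12 | intermediate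
25 | (3aR,4R,6E,10R,11aR)-10-{[(tert-butyldimethylsilyl)oxy]methyl}-4-[(4-methoxybenzyl)oxy]-3-methylidene-2-oxo-2,3,3a,4,5,8,9,10,11,11a-decahydrocyclodeca[b]furan-6-carbaldehyde (not isolated) | C=C1C(=O)O[C@@H]2C[C@H](CO[Si](C)(C)C(C)(C)C)CC/C=C(/C=O)C[C@@H](OCc3ccc(OC)cc3)[C@@H]12 | intermediate
26 | (3aR,4R,6E,10R,11aR)-10-{[(tert-butyldimethylsilyl)oxy]methyl}-4-[(4-methoxybenzyl)oxy]-3-methylidene-2-oxo-2,3,3a,4,5,8,9,10,11,11a-decahydrocyclodeca[b]furan-6-carboxylic acid | C=C1C(=O)O[C@@H]2C[C@H](CO[Si](C)(C)C(C)(C)C)CC/C=C(/C(=O)O)C[C@@H](OCc3ccc(OC)cc3)[C@@H]12 | intermediate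
27 | methyl (3aR,4R,6E,10R,11aR)-10-{[(tert-butyldimethylsilyl)oxy]methyl}-4-[(4-methoxybenzyl)oxy]-3-methylidene-2-oxo-2,3,3a,4,5,8,9,10,11,11a-decahydrocyclodeca[b]furan-6-carboxylate | C=C1C(=O)O[C@@H]2C[C@H](CO[Si](C)(C)C(C)(C)C)CC/C=C(/C(=O)OC)C[C@@H](OCc3ccc(OC)cc3)[C@@H]12 | intermediate
28 | methyl (3aR,4R,6E,10R,11aR)-10-{[(tert-butyldimethylsilyl)oxy]methyl}-4-hydroxy-3-methylidene-2-oxo-2,3,3a,4,5,8,9,10,11,11a-decahydrocyclodeca[b]furan-6-carboxylate | C=C1C(=O)O[C@@H]2C[C@H](CO[Si](C)(C)C(C)(C)C)CC/C=C(/C(=O)OC)C[C@@H](O)[C@@H]12 | intermediate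
29 | (R)-2-methylbutanoic acid | CC[C@@H](C)C(=O)O | starting material
30 | methyl (3aS,4R,6E,10R,11aR)-10-{[(tert-butyldimethylsilyl)oxy]methyl}-3-methylidene-4-{[(2R)-2-methylbutanoyl]oxy}-2-oxo-2,3,3a,4,5,8,9,10,11,11a-decahydrocyclodeca[b]furan-6-carboxylate | C=C1C(=O)O[C@@H]2C[C@H](CO[Si](C)(C)C(C)(C)C)CC/C=C(/C(=O)OC)C[C@@H](OC(=O)[C@H](C)CC)[C@@H]12 | intermediate
31 | methyl (3aS,4R,6E,10R,11aR)-10-(hydroxymethyl)-3-methylidene-4-{[(2R)-2-methylbutanoyl]oxy}-2-oxo-2,3,3a,4,5,8,9,10,11,11a-decahydrocyclodeca[b]furan-6-carboxylate | C=C1C(=O)O[C@@H]2C[C@H](CO)CC/C=C(/C(=O)OC)C[C@@H](OC(=O)[C@H](C)CC)[C@@H]12 | target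

**Step count and risk**

Total step count: 18. Longest linear sequence: 16 (steps 1–5 and 8–18, from 1 to 31); steps 6 and 7 make the vinyl bromide 12.

The three steps most likely to fail are steps 2, 9 and 11.

Step 2 (iron-catalysed alkenylation of the iodolactone) can fail because the Grignard reagent may attack the lactone or the organoiron intermediate may expel the neighbouring oxygen. The fallback sets out from 1 and comes back at 7. Reduce 1 with LiAlH4 to (R)-cyclohex-3-en-1-ylmethanol F1 and silylate it (TBSCl, imidazole) to the TBS ether F2. Epoxidise with mCPBA and separate the trans-epoxide F3, whose oxirane is anti to the CH2OTBS group. Open it with isopropenylmagnesium bromide and catalytic CuI; trans-diaxial (Fürst–Plattner) opening directs the alkenyl group to the ring carbon para to the side chain and gives the diaxial alcohol F4. Oxidise with Dess–Martin periodinane to the cis-ketone F5 and equilibrate with DBU to the trans-ketone 7.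

Step 9 (oxy-Cope rearrangement with alkylation in the same flask) can fail by loss of the C8 alkoxide from the enolate or by alkylation on the wrong face. The fallback sets out from 14 and comes back at 17. Run the rearrangement with KN(SiMe3)2 and 18-crown-6 at 0 °C and trap with Me3SiCl to isolate the regiodefined trimethylsilyl enol ether F6. Regenerate the enolate as its lithium salt with MeLi, lithium holding the C8 ether oxygen more firmly than potassium, and alkylate with methyl bromoacetate at −78 °C to reach 17.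

Step 11 (lactonization with inversion) can fail because a hindered ring alcohol may eliminate under Mitsunobu conditions or close through the activated acid with retention. The fallback sets out from 17 and comes back at 20. Reduce 17 with SmI2 and MeOH in THF at 0 °C, where the chelated ketyl of a beta-alkoxy ketone gives the 1,3-anti 6R hydroxy ester F7. Close it with PPTS in CH2Cl2, with retention, to the trans-lactone 20, so no inversion is needed.

**Further compounds**

F1 | step 2 | (R)-cyclohex-3-en-1-ylmethanol | C1[C@H](CO)CCC=C1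
F2 | step 2 | (R)-tert-butyl(cyclohex-3-en-1-ylmethoxy)dimethylsilane | C1[C@H](CO[Si](C)(C)C(C)(C)C)CCC=C1
F3 | step 2 | (1S,3R,6R)-3-{[(tert-butyldimethylsilyl)oxy]methyl}-7-oxabicyclo[4.1.0]heptane (trans-epoxide) | C1[C@H](CO[Si](C)(C)C(C)(C)C)CC[C@H]2O[C@@H]12
F4 | step 2 | (1S,2R,5R)-5-{[(tert-butyldimethylsilyl)oxy]methyl}-2-(prop-1-en-2-yl)cyclohexan-1-ol | O[C@H]1C[C@H](CO[Si](C)(C)C(C)(C)C)CC[C@@H]1C(C)=C
F5 | step 2 | (2R,5R)-5-{[(tert-butyldimethylsilyl)oxy]methyl}-2-(prop-1-en-2-yl)cyclohexan-1-one (cis) | O=C1C[C@H](CO[Si](C)(C)C(C)(C)C)CC[C@@H]1C(C)=C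
F6 | step 9 | {[(1Z,3R,5E,9R)-9-{[(tert-butyldimethylsilyl)oxy]methyl}-3-[(4-methoxybenzyl)oxy]-5-methylcyclodeca-1,5-dien-1-yl]oxy}trimethylsilane | C[Si](C)(C)O/C1=C\[C@H](OCc2ccc(OC)cc2)C/C(C)=C/CC[C@@H](CO[Si](C)(C)C(C)(C)C)C1
F7 | step 11 | methyl 2-[(1S,2R,4E,8R,10R)-8-{[(tert-butyldimethylsilyl)oxy]methyl}-10-hydroxy-2-[(4-methoxybenzyl)oxy]-4-methylcyclodec-4-en-1-yl]acetate | COC(=O)C[C@H]1[C@H](O)C[C@H](CO[Si](C)(C)C(C)(C)C)CC/C=C(\C)C[C@H]1OCc2ccc(OC)cc2
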